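**Strategy.** The cyclobutane (C1, C9, C10, C11; caryophyllane numbering) carries C8 of the nine-membered ring on C9 and the peroxy-hemiketal carbon C12 on C11 in a cis-1,3 relationship. A two-carbon tether C12–C8 therefore lets an intramolecular crossed enone–alkene [2+2] photocycloaddition of an acyclic hexa-1,5-dien-3-one close the ring, forming C10–C11 and C9–C1 at once and giving a strained bicyclo[2.1.1]hexan-2-one. Strain-assisted oxidative cleavage of C8–C12 then unveils a differentiated aldehyde (C8) and ester (C12). The nine-membered ring follows by allylic alkylation, the dioxinol by epoxide perhydrolysis, and the ring epoxide comes last.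

Key step: step 5

Numbering used below: C1 and C9 are the ring-fusion CH carbons (C1 next to C2H2, C9 next to C8); C8 bears the exocyclic methylidene; C4(CH3)/C5 are the epoxide carbons; C10 is the cyclobutane CH2; C11 the quaternary cyclobutane carbon; C12 the hemiketal carbon; C13=C14 the dioxine alkene; C15 the carbon bearing CH3 and CH2OH.

Remark 1: the peroxy-hemiketal carbon C12 is configurationally labile (ring–chain tautomerism through the (Z)-γ-hydroperoxy enone); its 12R configuration is assumed to be the thermodynamically preferred anomer.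

Remark 2: the borane enantiomer in step 3 is chosen for the sense of stereochemical relay argued in step 5; if the relay ran the other way, the enantiomeric borane would correct it without changing the route.

**Step 1**
Reactants: 1 geranyl acetate
Product: 2 (2E,6E)-8-hydroxy-3,7-dimethylocta-2,6-dien-1-yl acetate
Conditions: SeO2 (cat.), t-BuOOH, salicylic acid (cat.), CH2Cl2, rt
Reagents that add atoms: tert-butyl hydroperoxide CC(C)(C)OO; selenium dioxide O=[Se]=O (catalytic oxygen carrier)
Why: SeO2/t-BuOOH allylic oxidation (ene reaction, then [2,3]-sigmatropic shift) attacks the E-methyl group of the electron-richer terminal alkene, the other alkene being deactivated by the allylic acetate, and gives the (6E)-allylic alcohol.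

**Step 2**
Reactants: 2 (2E,6E)-8-hydroxy-3,7-dimethylocta-2,6-dien-1-yl acetate
Product: 3 (2E,6E)-3,7-dimethyl-8-oxoocta-2,6-dien-1-yl acetate
Conditions: MnO2, CH2Cl2, rt
Reagents that add atoms: none
Why: MnO2 oxidises the primary allylic alcohol to the (E)-enal without touching the acetate or the alkene geometry.

**Step 3**
Reactants: 3 (2E,6E)-3,7-dimethyl-8-oxoocta-2,6-dien-1-yl acetate; 4 allyl methoxymethyl ether
Product: 6 (2E,6E,8S,9S)-8-hydroxy-9-(methoxymethoxy)-3,7-dimethylundeca-2,6,10-trien-1-yl acetate, via (Z)-γ-(methoxymethoxy)allyl-diisopinocampheylborane 5 (not isolated)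
Conditions: 4, s-BuLi, THF, −78 °C; (+)-Ipc2BOMe [from (−)-α-pinene]; BF3·OEt2; then 3, −78 °C; ethanolamine work-up
Reagents that add atoms: none
Why: Brown γ-alkoxyallylboration: the (Z)-alkoxyallylborane 5 adds to the aldehyde through a chair transition state on its Re face (Ipc groups from (−)-α-pinene), which sets the MOM-bearing carbon (future C8) as S with syn relative configuration, while the carbinol centre is oxidised in step 4 and the acetate survives the non-basic work-up.

**Step 4**
Reactants: 6 (2E,6E,8S,9S)-8-hydroxy-9-(methoxymethoxy)-3,7-dimethylundeca-2,6,10-trien-1-yl acetate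
Product: 7 (2E,6E,9S)-9-(methoxymethoxy)-3,7-dimethyl-8-oxoundeca-2,6,10-trien-1-yl acetate
Conditions: Dess–Martin periodinane, NaHCO3, CH2Cl2, 0 °C
Reagents that add atoms: none
Why: Buffered Dess–Martin oxidation gives the conjugated enone under neutral conditions, so the α-alkoxy, doubly allylic C–H of the stereocentre is not enolised (no epimerisation, no migration of the vinyl group into conjugation).

**Step 5**
Reactants: 7 (2E,6E,9S)-9-(methoxymethoxy)-3,7-dimethyl-8-oxoundeca-2,6,10-trien-1-yl acetate
Product: 8 (2E)-5-[(1S,3S,4R,5S)-3-(methoxymethoxy)-1-methyl-2-oxobicyclo[2.1.1]hexan-5-yl]-3-methylpent-2-en-1-yl acetate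
Conditions: hν (350 nm), degassed benzene (0.005 M), rt
Reagents that add atoms: none
Why: Direct excitation of the acyclic enone and intersystem crossing give the twisted ππ* triplet, whose β-carbon C1 attacks the unsubstituted internal vinyl carbon C9 (rule of five), and the resulting 1,4-biradical (primary C10, α-keto tertiary C11) closes the C10–C11 bond after spin inversion; the closest known reaction type is the crossed intramolecular enone–alkene [2+2] photocycloaddition of hexa-1,5-dien-3-ones to bicyclo[2.1.1]hexan-2-ones. The cyclopentanone ring C1–C11–C12–C8–C9 closes by 5-exo-trig radical attack and the cyclobutane C1–C9–C10–C11 by 1,4-biradical recombination, which completes the bicycle. C11 and C9 become bridgeheads, so their configuration follows from the face on which the vinyl group reacts, and this face is relayed from the C8 stereocentre, whose MOM ether should lie pseudo-equatorial and trans to C10 in the chair-like 5-exo transition state and therefore end syn to the C1 bridge. C1 is then gated sterically: with the alkoxy group filling the sector between C1 and the two-carbon bridge, the side chain is pushed anti, which is the trans relation to C8 and C12 required on the cyclobutane. The step needs crossed over straight regioselectivity (secured by the two-atom tether and the unsubstituted C9), preference for the vinyl group over the remote C4=C5 alkene (bonding there would have to start from the hindered α-carbon C11 and create a quaternary centre) and the diastereoselectivity just described; E/Z isomerisation of the enone is harmless because the biradical does not remember alkene geometry, and 350 nm light spares the saturated ketone product. Bicycles from the minor facial series should mostly carry the chain syn and are diastereomers removable by chromatography, so enantiopurity is preserved after C8 is excised.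

**Step 6**
Reactants: 8 (2E)-5-[(1S,3S,4R,5S)-3-(methoxymethoxy)-1-methyl-2-oxobicyclo[2.1.1]hexan-5-yl]-3-methylpent-2-en-1-yl acetate
Product: 9 (2E)-5-[(1S,3S,4R,5S)-3-hydroxy-1-methyl-2-oxobicyclo[2.1.1]hexan-5-yl]-3-methylpent-2-en-1-yl acetate
Conditions: Me2BBr, CH2Cl2, −78 °C; then aq. NaHCO3
Reagents that add atoms: none
Why: Me2BBr cleaves the methoxymethyl acetal at low temperature (bromide attack on the boron-activated acetal, hydrolysis of the bromomethyl ether on work-up) without ionising the allylic acetate, exposing the α-hydroxy ketone.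

**Step 7**
Reactants: 9 (2E)-5-[(1S,3S,4R,5S)-3-hydroxy-1-methyl-2-oxobicyclo[2.1.1]hexan-5-yl]-3-methylpent-2-en-1-yl acetate
Product: 10 methyl (1S,2S,3R)-2-[(3E)-5-acetoxy-3-methylpent-3-en-1-yl]-3-formyl-1-methylcyclobutane-1-carboxylate
Conditions: Pb(OAc)4, MeOH–benzene (1:1), 0 °C
Reagents that add atoms: methanol CO
Why: The strained ketone adds methanol to its hemiketal, which undergoes Criegee-type glycol cleavage of C8–C12 with release of ring strain to give the C12 methyl ester and the C8 aldehyde; C1, C9 and C11 are untouched, and the epimerisable C9 already has the favoured trans relation to the C1 side chain.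

**Step 8**
Reactants: 10 methyl (1S,2S,3R)-2-[(3E)-5-acetoxy-3-methylpent-3-en-1-yl]-3-formyl-1-methylcyclobutane-1-carboxylate; 11 ethyl diazoacetate
Product: 12 methyl (1S,2S,3R)-2-[(3E)-5-acetoxy-3-methylpent-3-en-1-yl]-3-(3-ethoxy-3-oxopropanoyl)-1-methylcyclobutane-1-carboxylate
Conditions: SnCl2 (10 mol %), CH2Cl2, rt
Reagents that add atoms: none
Why: Roskamp reaction: SnCl2-catalysed addition of the diazo ester to the aldehyde, 1,2-hydride shift and loss of N2 give the β-keto ester chemoselectively, installing C7 as a stabilised nucleophile.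

**Step 9**
Reactants: 12 methyl (1S,2S,3R)-2-[(3E)-5-acetoxy-3-methylpent-3-en-1-yl]-3-(3-ethoxy-3-oxopropanoyl)-1-methylcyclobutane-1-carboxylate
Product: 13 7-ethyl 11-methyl (1S,4E,9R,11S)-4,11-dimethyl-8-oxobicyclo[7.2.0]undec-4-ene-7,11-dicarboxylate (C7 epimers)
Conditions: NaH, THF, 0 °C; slow addition to Pd(PPh3)4 (10 mol %), THF, reflux (final 0.002 M)
Reagents that add atoms: none
Why: Tsuji–Trost macrocyclisation: zerovalent palladium ionises the allylic acetate to the syn π-allyl complex and the soft β-keto ester enolate attacks its less substituted terminus C6 anti to palladium under high dilution, closing the nine-membered ring through C6–C7 with retention of the (E)-C4=C5 geometry (the new C7 centre is lost in step 10).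

**Step 10**
Reactants: 13 7-ethyl 11-methyl (1S,4E,9R,11S)-4,11-dimethyl-8-oxobicyclo[7.2.0]undec-4-ene-7,11-dicarboxylate
Product: 14 methyl (1S,4E,9R,11S)-4,11-dimethyl-8-oxobicyclo[7.2.0]undec-4-ene-11-carboxylate
Conditions: NaCl, H2O, DMSO, 150 °C
Reagents that add atoms: none
Why: Krapcho dealkoxycarbonylation removes the activated ethoxycarbonyl group under neutral conditions while the hindered, non-activated C12 methyl ester stays, and C9 next to the ketone keeps the thermodynamically favoured trans ring fusion.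

**Step 11**
Reactants: 14 methyl (1S,4E,9R,11S)-4,11-dimethyl-8-oxobicyclo[7.2.0]undec-4-ene-11-carboxylate
Product: 15 methyl (1S,4E,9R,11S)-4,11-dimethyl-8-methylidenebicyclo[7.2.0]undec-4-ene-11-carboxylate
Conditions: Ph3PCH3Br, KOt-Bu, THF, 0 °C to rt
Reagents that add atoms: methyltriphenylphosphonium bromide C[P+](c1ccccc1)(c1ccccc1)c1ccccc1.[Br-]
Why: Wittig methylenation installs the exocyclic C8 methylidene; the neopentyl-type ester does not react and any enolisation at C9 returns the more stable trans fusion.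

**Step 12**
Reactants: 15 methyl (1S,4E,9R,11S)-4,11-dimethyl-8-methylidenebicyclo[7.2.0]undec-4-ene-11-carboxylate
Product: 16 (1S,4E,9R,11S)-N-methoxy-N,4,11-trimethyl-8-methylidenebicyclo[7.2.0]undec-4-ene-11-carboxamide
Conditions: MeNH(OMe)·HCl, i-PrMgCl (excess), THF, −20 °C to rt
Reagents that add atoms: N,O-dimethylhydroxylamine hydrochloride CNOC.Cl
Why: The chloromagnesium amide of N,O-dimethylhydroxylamine converts the hindered ester into the Weinreb amide through a stable chelated tetrahedral intermediate, preparing C12 for a single acylation.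

**Step 13**
Reactants: 17 (2S)-(2-methyloxiran-2-yl)methanol [(S)-2-methylglycidol]
Product: 18 (2R)-2-methyloxirane-2-carbaldehyde
Conditions: TEMPO (cat.), PhI(OAc)2, CH2Cl2, rt; used as a solution
Reagents that add atoms: none
Why: Oxoammonium (TEMPO) oxidation gives the aldehyde under mild, non-nucleophilic conditions that spare the epoxide; the quaternary stereocentre cannot epimerise (the descriptor changes only through substituent priorities).

**Step 14**
Reactants: 18 (2R)-2-methyloxirane-2-carbaldehyde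
Product: 19 (2S)-2-ethynyl-2-methyloxirane
Conditions: dimethyl (1-diazo-2-oxopropyl)phosphonate, K2CO3, MeOH, 0 °C to rt
Reagents that add atoms: dimethyl (1-diazo-2-oxopropyl)phosphonate COP(=O)(OC)C(=[N+]=[N-])C(C)=O
Why: Ohira–Bestmann (Seyferth–Gilbert) homologation converts the non-enolisable aldehyde into the terminal alkyne through an alkylidene carbene 1,2-shift, leaving the epoxide and its configuration untouched.

**Step 15**
Reactants: 16 (1S,4E,9R,11S)-N-methoxy-N,4,11-trimethyl-8-methylidenebicyclo[7.2.0]undec-4-ene-11-carboxamide; 19 (2S)-2-ethynyl-2-methyloxirane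
Product: 21 1-[(1S,4E,9R,11S)-4,11-dimethyl-8-methylidenebicyclo[7.2.0]undec-4-en-11-yl]-3-[(2S)-2-methyloxiran-2-yl]prop-2-yn-1-one, via lithium acetylide 20 (not isolated)
Conditions: 19, n-BuLi, THF, −78 °C; then 16, −78 to 0 °C; aq. NH4Cl
Reagents that add atoms: none
Why: Weinreb ketone synthesis: the lithium acetylide adds once to the amide and the chelated adduct collapses to the ynone on work-up, and at low temperature the acetylide does not open the epoxide.

**Step 16**
Reactants: 21 1-[(1S,4E,9R,11S)-4,11-dimethyl-8-methylidenebicyclo[7.2.0]undec-4-en-11-yl]-3-[(2S)-2-methyloxiran-2-yl]prop-2-yn-1-one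
Product: 22 (2Z)-1-[(1S,4E,9R,11S)-4,11-dimethyl-8-methylidenebicyclo[7.2.0]undec-4-en-11-yl]-3-[(2S)-2-methyloxiran-2-yl]prop-2-en-1-one
Conditions: H2 (1 atm), Pd/CaCO3 poisoned with Pb(OAc)2 (Lindlar catalyst), quinoline, EtOAc, rt, stopped at one equivalent
Reagents that add atoms: none
Why: Lindlar semi-hydrogenation adds H2 syn to the alkyne to give the (Z)-enone needed for ring closure, and the poisoned catalyst should spare the tri- and 1,1-disubstituted alkenes and the vinyl epoxide.

**Step 17**
Reactants: 22 (2Z)-1-[(1S,4E,9R,11S)-4,11-dimethyl-8-methylidenebicyclo[7.2.0]undec-4-en-11-yl]-3-[(2S)-2-methyloxiran-2-yl]prop-2-en-1-one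
Product: 24 (3R,6R)-3-[(1S,4E,9R,11S)-4,11-dimethyl-8-methylidenebicyclo[7.2.0]undec-4-en-11-yl]-6-(hydroxymethyl)-6-methyl-3,6-dihydro-1,2-dioxin-3-ol, via C12 hydroperoxy hemiketal 23 (not isolated)
Conditions: anhydrous H2O2 in Et2O, H3PMo12O40 (cat.), 0 °C to rt
Reagents that add atoms: hydrogen peroxide OO
Why: Acid-catalysed perhydrolysis of an epoxy ketone: H2O2 adds reversibly to the ketone and the hydroperoxy oxygen opens the activated epoxide at its tertiary carbon C15 in a 6-exo-tet mode with inversion (S epoxide gives 15R), releasing the CH2OH group and closing the dihydro-1,2-dioxin-3-ol, while C12 settles by ring–chain equilibration in the anomerically stabilised 12R form (see remark 1).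

**Step 18**
Reactants: 24 (3R,6R)-3-[(1S,4E,9R,11S)-4,11-dimethyl-8-methylidenebicyclo[7.2.0]undec-4-en-11-yl]-6-(hydroxymethyl)-6-methyl-3,6-dihydro-1,2-dioxin-3-ol
Product: 25 (3R,6R)-3-[(1S,4S,5S,9R,11S)-4,5-epoxy-4,11-dimethyl-8-methylidenebicyclo[7.2.0]undecan-11-yl]-6-(hydroxymethyl)-6-methyl-3,6-dihydro-1,2-dioxin-3-ol (CNP0273942.1)
Conditions: mCPBA (1.0 equiv), NaHCO3, CH2Cl2, −20 to 0 °C
Reagents that add atoms: 3-chloroperoxybenzoic acid OOC(=O)c1cccc(Cl)c1
Why: Prilezhaev epoxidation: the strained, electron-rich (E)-trisubstituted C4=C5 alkene should react faster than the 1,1-disubstituted methylidene and the deactivated dioxine alkene, and peracid attack on the exposed outer face of the predominant ring conformers should give the (4S,5S)-epoxide, as in the caryophyllene to caryophyllene oxide conversion.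

**Compound list**

1 | geranyl acetate [(2E)-3,7-dimethylocta-2,6-dien-1-yl acetate] | CC(C)=CCC/C(C)=C/COC(C)=O | starting material
2 | (2E,6E)-8-hydroxy-3,7-dimethylocta-2,6-dien-1-yl acetate | OC/C(C)=C/CC/C(C)=C/COC(C)=O | intermediate
3 | (2E,6E)-3,7-dimethyl-8-oxoocta-2,6-dien-1-yl acetate | O=C/C(C)=C/CC/C(C)=C/COC(C)=O | intermediate
4 | allyl methoxymethyl ether [3-(methoxymethoxy)prop-1-ene] | C=CCOCOC | starting material
5 | [(2Z)-3-(methoxymethoxy)prop-2-en-1-yl]diisopinocampheylborane (both isopinocampheyl groups from (−)-α-pinene) | COCO/C=C\CB([C@H]1C[C@H]2C[C@@H]([C@@H]1C)C2(C)C)[C@H]1C[C@H]2C[C@@H]([C@@H]1C)C2(C)C | intermediate (not isolated)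
6 | (2E,6E,8S,9S)-8-hydroxy-9-(methoxymethoxy)-3,7-dimethylundeca-2,6,10-trien-1-yl acetate | C=C[C@H](OCOC)[C@@H](O)/C(C)=C/CC/C(C)=C/COC(C)=O | intermediate
7 | (2E,6E,9S)-9-(methoxymethoxy)-3,7-dimethyl-8-oxoundeca-2,6,10-trien-1-yl acetate | C=C[C@H](OCOC)C(=O)/C(C)=C/CC/C(C)=C/COC(C)=O | intermediate
8 | (2E)-5-[(1S,3S,4R,5S)-3-(methoxymethoxy)-1-methyl-2-oxobicyclo[2.1.1]hexan-5-yl]-3-methylpent-2-en-1-yl acetate | C[C@]12C(=O)[C@@H](OCOC)[C@H](C1)[C@@H]2CC/C(C)=C/COC(C)=O | intermediate
9 | (2E)-5-[(1S,3S,4R,5S)-3-hydroxy-1-methyl-2-oxobicyclo[2.1.1]hexan-5-yl]-3-methylpent-2-en-1-yl acetate | C[C@]12C(=O)[C@@H](O)[C@H](C1)[C@@H]2CC/C(C)=C/COC(C)=O | intermediate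
10 | methyl (1S,2S,3R)-2-[(3E)-5-acetoxy-3-methylpent-3-en-1-yl]-3-formyl-1-methylcyclobutane-1-carboxylate | COC(=O)[C@@]1(C)C[C@@H](C=O)[C@@H]1CC/C(C)=C/COC(C)=O | intermediate
11 | ethyl diazoacetate | CCOC(=O)C=[N+]=[N-] | starting material
12 | methyl (1S,2S,3R)-2-[(3E)-5-acetoxy-3-methylpent-3-en-1-yl]-3-(3-ethoxy-3-oxopropanoyl)-1-methylcyclobutane-1-carboxylate | COC(=O)[C@@]1(C)C[C@@H](C(=O)CC(=O)OCC)[C@@H]1CC/C(C)=C/COC(C)=O | intermediate
13 | 7-ethyl 11-methyl (1S,4E,9R,11S)-4,11-dimethyl-8-oxobicyclo[7.2.0]undec-4-ene-7,11-dicarboxylate (C7 epimers) | COC(=O)[C@@]1(C)C[C@@H]2[C@@H]1CC/C(C)=C/CC(C(=O)OCC)C2=O | intermediate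
14 | methyl (1S,4E,9R,11S)-4,11-dimethyl-8-oxobicyclo[7.2.0]undec-4-ene-11-carboxylate | COC(=O)[C@@]1(C)C[C@@H]2[C@@H]1CC/C(C)=C/CCC2=O | intermediate
15 | methyl (1S,4E,9R,11S)-4,11-dimethyl-8-methylidenebicyclo[7.2.0]undec-4-ene-11-carboxylate | COC(=O)[C@@]1(C)C[C@@H]2[C@@H]1CC/C(C)=C/CCC2=C | intermediate
16 | (1S,4E,9R,11S)-N-methoxy-N,4,11-trimethyl-8-methylidenebicyclo[7.2.0]undec-4-ene-11-carboxamide | CON(C)C(=O)[C@@]1(C)C[C@@H]2[C@@H]1CC/C(C)=C/CCC2=C | intermediate
17 | (2S)-(2-methyloxiran-2-yl)methanol [(S)-2-methylglycidol] | OC[C@@]1(C)CO1 | starting material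
18 | (2R)-2-methyloxirane-2-carbaldehyde | O=C[C@@]1(C)CO1 | intermediate
19 | (2S)-2-ethynyl-2-methyloxirane | C#C[C@@]1(C)CO1 | intermediate
20 | lithium [(2S)-2-methyloxiran-2-yl]acetylide | [Li]C#C[C@@]1(C)CO1 | intermediate (not isolated)
21 | 1-[(1S,4E,9R,11S)-4,11-dimethyl-8-methylidenebicyclo[7.2.0]undec-4-en-11-yl]-3-[(2S)-2-methyloxiran-2-yl]prop-2-yn-1-one | O=C(C#C[C@@]1(C)CO1)[C@@]1(C)C[C@@H]2[C@@H]1CC/C(C)=C/CCC2=C | intermediate
22 | (2Z)-1-[(1S,4E,9R,11S)-4,11-dimethyl-8-methylidenebicyclo[7.2.0]undec-4-en-11-yl]-3-[(2S)-2-methyloxiran-2-yl]prop-2-en-1-one | O=C(/C=C\[C@@]1(C)CO1)[C@@]1(C)C[C@@H]2[C@@H]1CC/C(C)=C/CCC2=C | intermediate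
23 | (2Z)-1-[(1S,4E,9R,11S)-4,11-dimethyl-8-methylidenebicyclo[7.2.0]undec-4-en-11-yl]-1-hydroperoxy-3-[(2S)-2-methyloxiran-2-yl]prop-2-en-1-ol (C1 epimers) | OOC(O)(/C=C\[C@@]1(C)CO1)[C@@]1(C)C[C@@H]2[C@@H]1CC/C(C)=C/CCC2=C | intermediate (not isolated)
24 | (3R,6R)-3-[(1S,4E,9R,11S)-4,11-dimethyl-8-methylidenebicyclo[7.2.0]undec-4-en-11-yl]-6-(hydroxymethyl)-6-methyl-3,6-dihydro-1,2-dioxin-3-ol | C=C1CC/C=C(C)/CC[C@H]2[C@H]1C[C@]2(C)[C@@]1(O)C=C[C@](C)(CO)OO1 | intermediate
25 | (3R,6R)-3-[(1S,4S,5S,9R,11S)-4,5-epoxy-4,11-dimethyl-8-methylidenebicyclo[7.2.0]undecan-11-yl]-6-(hydroxymethyl)-6-methyl-3,6-dihydro-1,2-dioxin-3-ol (CNP0273942.1) | C=C1CC[C@@H]2O[C@@]2(C)CC[C@H]2[C@H]1C[C@]2(C)[C@@]1(O)C=C[C@](C)(CO)OO1 | target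

**Total step count:** 18. **Longest linear sequence:** 16 steps (steps 1–12 and 15–18, from geranyl acetate); steps 13–14 make the alkyne fragment.

**Steps most likely to fail**

1. Step 5 (key photocycloaddition). The relay from C8 may be weak, so that both facial series form. Where the alkoxy group does not block the sector next to the two-carbon bridge, the side chain on C1 may settle syn. The triplet may also partition into 1,6-(straight) closure, into bonding with the remote C4=C5 alkene, or into Norrish type 1 cleavage of the doubly activated C8–C12 bond. Fallback: replace the small acetal by a bulky silyl ether, which both strengthens the pseudo-equatorial preference and acts as a steric gate for C1. The fallback sets out from 7. Me2BBr at −78 °C gives (2E,6E,9S)-9-hydroxy-3,7-dimethyl-8-oxoundeca-2,6,10-trien-1-yl acetate F1. TIPSOTf and 2,6-lutidine at −78 °C give (2E,6E,9S)-3,7-dimethyl-8-oxo-9-[(triisopropylsilyl)oxy]undeca-2,6,10-trien-1-yl acetate F2. Irradiation at 350 nm gives (2E)-3-methyl-5-[(1S,3S,4R,5S)-1-methyl-2-oxo-3-[(triisopropylsilyl)oxy]bicyclo[2.1.1]hexan-5-yl]pent-2-en-1-yl acetate F3. Buffered TBAF/AcOH removes the silyl group and the route is rejoined at 9.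

2. Step 17 (perhydrolysis and dioxinol closure). The acid needed to activate the epoxide may trigger transannular cyclisation or peroxidation of the strained (E)-cyclononene. The tertiary allylic centre may ionise, with loss of configuration at C15 or allylic transposition. H2O2 may add in conjugate fashion, or the (Z)-enone may isomerise before closure. Fallback: make the C15–O–O bond on the small fragment, where no acid-labile ring is present, and carry it as a cyclic peroxyketal. The fallback sets out from 18. Stork–Zhao olefination (Ph3PCH2I iodide, NaHMDS, −78 °C) gives (2S)-2-[(Z)-2-iodoethenyl]-2-methyloxirane F6. Perhydrolysis (H2O2, cat. H3PMo12O40, Et2O) with inversion gives (2R,3Z)-2-hydroperoxy-4-iodo-2-methylbut-3-en-1-ol F7. 2,2-Dimethoxypropane with cat. PPTS gives (6R)-6-[(Z)-2-iodoethenyl]-3,3,6-trimethyl-1,2,4-trioxane F8. Iodine–lithium exchange (t-BuLi, Et2O, −78 °C) and acylation with Weinreb amide 16 give (2Z)-1-[(1S,4E,9R,11S)-4,11-dimethyl-8-methylidenebicyclo[7.2.0]undec-4-en-11-yl]-3-[(6R)-3,3,6-trimethyl-1,2,4-trioxan-6-yl]prop-2-en-1-one F9. Mild transketalisation (PPTS, THF–H2O) releases acetone and the hydroperoxy alcohol closes onto the ketone, rejoining the route at 24.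

3. Step 9 (macrocyclisation). Ring strain in the transition state may slow closure enough for oligomerisation, for attack at the substituted allyl terminus C4 (seven-membered ring), or for syn–anti isomerisation of the π-allyl complex with erosion of the (E)-geometry. Fallback: a base-mediated SN2 ring closure that cannot scramble the alkene. The fallback sets out from 12. K2CO3 in EtOH at 0 °C removes the acetate to give methyl (1S,2S,3R)-3-(3-ethoxy-3-oxopropanoyl)-2-[(3E)-5-hydroxy-3-methylpent-3-en-1-yl]-1-methylcyclobutane-1-carboxylate F4. NCS/Me2S gives methyl (1S,2S,3R)-2-[(3E)-5-chloro-3-methylpent-3-en-1-yl]-3-(3-ethoxy-3-oxopropanoyl)-1-methylcyclobutane-1-carboxylate F5. Cs2CO3 with cat. NaI in MeCN at high dilution closes the ring by direct displacement at C6 and returns to 13.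

**Further compounds**

F1 | step 5 | (2E,6E,9S)-9-hydroxy-3,7-dimethyl-8-oxoundeca-2,6,10-trien-1-yl acetate | C=C[C@H](O)C(=O)/C(C)=C/CC/C(C)=C/COC(C)=O
F2 | step 5 | (2E,6E,9S)-3,7-dimethyl-8-oxo-9-[(triisopropylsilyl)oxy]undeca-2,6,10-trien-1-yl acetate | C=C[C@H](O[Si](C(C)C)(C(C)C)C(C)C)C(=O)/C(C)=C/CC/C(C)=C/COC(C)=O
F3 | step 5 | (2E)-3-methyl-5-[(1S,3S,4R,5S)-1-methyl-2-oxo-3-[(triisopropylsilyl)oxy]bicyclo[2.1.1]hexan-5-yl]pent-2-en-1-yl acetate | C[C@]12C(=O)[C@@H](O[Si](C(C)C)(C(C)C)C(C)C)[C@H](C1)[C@@H]2CC/C(C)=C/COC(C)=O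
F4 | step 9 | methyl (1S,2S,3R)-3-(3-ethoxy-3-oxopropanoyl)-2-[(3E)-5-hydroxy-3-methylpent-3-en-1-yl]-1-methylcyclobutane-1-carboxylate | COC(=O)[C@@]1(C)C[C@@H](C(=O)CC(=O)OCC)[C@@H]1CC/C(C)=C/CO
F5 | step 9 | methyl (1S,2S,3R)-2-[(3E)-5-chloro-3-methylpent-3-en-1-yl]-3-(3-ethoxy-3-oxopropanoyl)-1-methylcyclobutane-1-carboxylate | COC(=O)[C@@]1(C)C[C@@H](C(=O)CC(=O)OCC)[C@@H]1CC/C(C)=C/CCl
F6 | step 17 | (2S)-2-[(Z)-2-iodoethenyl]-2-methyloxirane | I/C=C\[C@@]1(C)CO1
F7 | step 17 | (2R,3Z)-2-hydroperoxy-4-iodo-2-methylbut-3-en-1-ol | I/C=C\[C@](C)(CO)OO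
F8 | step 17 | (6R)-6-[(Z)-2-iodoethenyl]-3,3,6-trimethyl-1,2,4-trioxane | I/C=C\[C@]1(C)COC(C)(C)OO1
F9 | step 17 | (2Z)-1-[(1S,4E,9R,11S)-4,11-dimethyl-8-methylidenebicyclo[7.2.0]undec-4-en-11-yl]-3-[(6R)-3,3,6-trimethyl-1,2,4-trioxan-6-yl]prop-2-en-1-one | O=C(/C=C\[C@]1(C)COC(C)(C)OO1)[C@@]1(C)C[C@@H]2[C@@H]1CC/C(C)=C/CCC2=C
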